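The reading at 8.0 min was the business of this meeting: blue has everything in from the start, violet and teal each have one reactant fed, and green is fed cold and then warmed.

| flask | starting complex | incoming ligand | leaving ligand | capture agent | temperature | remark | time |
|---|---|---|---|---|---|---|---|
| north-west | 0.034 M | 0.017 M | 0.017 M | 0.0102 M | 110 °C | run made earlier |  |
| south-east | 0.034 M | 0.017 M | 0.017 M | 0.020 M | 110 °C | run made earlier |  |
| violet | 0.034 M (fed, over 1.5 min) | 0.0170 M | 0.0170 M | 0.0102 M | 110 °C | all else is in the flask from the start; the feed brings no volume worth counting | 8.0 min |
| teal | 0.034 M | 0.0170 M (fed, over 1.5 min) | 0.0170 M | 0.0102 M | 110 °C | all else is in the flask from the start; the feed brings no volume worth counting | 8.0 min |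
| green | 0.034 M | 0.0170 M (fed, over 1.5 min) | 0.0170 M | 0.0102 M |  | the addition at 80 °C, then warmed to 110 °C; the feed brings no volume worth counting | 8.0 min |
| blue | 0.034 M | 0.0170 M | 0.0170 M | 0.0102 M | 110 °C | everything together at the start | 8.0 min |

- north-west (time / min: complex with two exchanged / %, complex with three exchanged / %, starting complex / %): 0.250: 1.0, 0, 96.6; 0.667: 0.9, 0.4, 92.8; 1.33: 1.6, 0.5, 88.0; 2.00: 2.5, 0, 83.4; 3.00: 5.4, 0.1, 79.6; 4.00: 4.9, 0.6, 77.8; 5.00: 5.1, 1.6, 77.9
- south-east (time / min: complex with two exchanged / %, complex with three exchanged / %, starting complex / %): 0.333: 0, 0.6, 95.9; 0.667: 1.1, 0, 92.9; 1.00: 0.9, 0.2, 89.6; 1.33: 2.3, 0.6, 88.0; 1.50: 3.3, 0, 87.4; 2.00: 3.4, 0, 84.4; 2.50: 3.8, 0.4, 82.7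

(scatter of a reading: 0.5 percentage points)

- candidate steps: starting complex + incoming ligand <-> leaving ligand + complex with one exchanged; complex with one exchanged + incoming ligand <-> leaving ligand + complex with two exchanged; complex with two exchanged + incoming ligand <-> leaving ligand + complex with three exchanged; complex with one exchanged + capture agent -> trapped intermediate; complex with two exchanged -> over-reaction product; complex with one exchanged -> side product
- the earlier runs do not show what temperature does; that part of a forecast is a guess

* which flask leads in share of complex with two exchanged in complex with two exchanged plus complex with three exchanged ("all alike" within 1.5 percentage points) (violet / teal / green / blue / all alike)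
* share of complex with two exchanged in complex with two exchanged plus complex with three exchanged at the end, violet
* share of complex with two exchanged in complex with two exchanged plus complex with three exchanged at the end, teal
* share of complex with two exchanged in complex with two exchanged plus complex with three exchanged at the end, green
* share of complex with two exchanged in complex with two exchanged plus complex with three exchanged at the end, blue

The chair noted that the north-west run has the same charges as blue, and that its complex with three exchanged reads no higher than 1.6 %, against a scatter of 0.5 percentage points. I proposed pooling the north-west readings from 3.00 min to 5.00 min. Complex with three exchanged over complex with two exchanged then gives a ratio r of 0.149, a reading that carries that scatter, at the middle time 4.00 min. Taking r to rise in step with time, I reckoned 0.299 for blue at 8.0 min. The share s of complex with two exchanged, the selectivity, then comes to 77.0 %.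

I then argued about the feeds. A steady feed leaves a shortfall against a flask charged at once, and that shortfall shrinks in a straight line to nothing. Integrating it gives half a feed time of lost contact. So I named the feed delay share f, half the feed time over the reading time, 9.38 %. If r follows contact time, a feed moves s by s(1 − s)f, which is 1.7 points, to be held against the margin of 1.5 points. That reckoned gap rests on north-west readings of complex with three exchanged of 0.1 %, 0.6 % and 1.6 %, each with a scatter of 0.5 points, so I would not name a leader, and I called green's cold start a guess.

The forecast differed. It gave blue 70 % (range 57 % to 81 %), violet 66 %, teal 72 % and green 75 %, with green leading, and said of the feed, in its words, “so the effects are modest”.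

The flask gives blue 86.2 %, violet 86.5 %, teal 86.7 % and green 87.1 %, so the answer is all alike.

    starting complex + incoming ligand ⇌ leaving ligand + complex with one exchanged (K = 1.00, k = 7.40 L mol⁻¹ min⁻¹, Ea = 68.0 kJ mol⁻¹, ΔH = 5.00 kJ mol⁻¹)
    complex with one exchanged + incoming ligand ⇌ leaving ligand + complex with two exchanged (K = 1.60, k = 29.0 L mol⁻¹ min⁻¹, Ea = 49.0 kJ mol⁻¹, ΔH = −22.0 kJ mol⁻¹)
    complex with two exchanged + incoming ligand ⇌ leaving ligand + complex with three exchanged (K = 0.770, k = 6.50 L mol⁻¹ min⁻¹, Ea = 72.0 kJ mol⁻¹, ΔH = −90.0 kJ mol⁻¹)
    complex with one exchanged + capture agent → trapped intermediate (k = 1.40 L mol⁻¹ min⁻¹, Ea = 92.0 kJ mol⁻¹)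
    complex with two exchanged → over-reaction product (k = 0.0120 min⁻¹, Ea = 120 kJ mol⁻¹)
    complex with one exchanged → side product (k = 0.0480 min⁻¹, Ea = 120 kJ mol⁻¹)
    (constants at 110 °C)

In blue at 8.00 min, 36 % of the incoming ligand charged is left. With blue's share put into the rule, s(1 − s)f gives 1.1 points, and teal stands 0.50 points above blue.

The runs stem from a simulated flask with made-up constants; the scatter is artificial.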